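**Retrosynthetic overview**
- No ring is formed: both 3,4-dimethoxyphenyl rings are bought, one in methyl eugenol 1 and one in 3-(3,4-dimethoxyphenyl)propanoic acid 2.
- Key disconnection: the alkyl C–O bond of the ester (O–CH2). This gives the carboxylate of 2 and a nucleophilic C3 chain, the primary alkylboronic ester 3.
- The C–O bond is made by an oxidative copper-catalysed C(sp3)–O coupling of 3 with sodium carboxylate 4, which is formed from 2 in the flask.
- 3 is disconnected at C–B to 1 (anti-Markovnikov hydroboration).
- Forward order: 1 → 3, then 3 + 2 → target 5. In sum this is a formal anti-Markovnikov hydroacyloxylation of 1 by 2.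

Assumption: the target SMILES has no stereocentre and the molecule is achiral, so there is no enantiomer to select and no stereocontrol is needed.

**Step 1**
Reactants: 1 methyl eugenol (4-allyl-1,2-dimethoxybenzene)
Product: 3 2-[3-(3,4-dimethoxyphenyl)propyl]-4,4,5,5-tetramethyl-1,3,2-dioxaborolane
Conditions: HBpin (1.2 equiv), [Ir(cod)Cl]2 (1.5 mol %), dppm (3 mol %), CH2Cl2, rt, 18 h; short silica plug
Reagents that add atoms: pinacolborane (HBpin), [H]B1OC(C)(C)C(C)(C)O1
Why: Iridium-catalysed anti-Markovnikov hydroboration of a terminal alkene puts boron on the terminal carbon with high linear selectivity, the aryl methyl ethers are inert, the reaction is a pure addition with no co-product, and no stereocentre is formed.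

**Step 2**
Reactants: 3 2-[3-(3,4-dimethoxyphenyl)propyl]-4,4,5,5-tetramethyl-1,3,2-dioxaborolane; 2 3-(3,4-dimethoxyphenyl)propanoic acid
Product: 5 3-(3,4-dimethoxyphenyl)propyl 3-(3,4-dimethoxyphenyl)propanoate, via sodium 3-(3,4-dimethoxyphenyl)propanoate 4 (not isolated)
Conditions: 2 (1.5 equiv), NaOSiMe3 (2.5 equiv), Cu(MeCN)4PF6 (10 mol %), 4,4′-di-tert-butyl-2,2′-bipyridine (12 mol %), (tBuO)2 (2.0 equiv), tBuOH/PhMe, N2, 55 °C, 16 h
Reagents that add atoms: none
Why: Proposed new method: copper-catalysed oxidative C(sp3)–O coupling of an unactivated primary alkylboronic ester with an aliphatic carboxylate; NaOSiMe3 turns 2 into carboxylate 4 and 3 into a silanolate "ate" complex, (tBuO)2 oxidises monovalent copper to a divalent copper κ2-carboxylate, the primary alkyl group moves from boron to copper, a second one-electron oxidation gives an alkyl(carboxylato) trivalent copper species, and SN2-like C–O reductive elimination at the unhindered CH2 (favoured over β-hydride loss because the chelating bipyridine leaves no free cis site) releases 5 and monovalent copper; no stereocentre is formed; the closest known reaction type is the Chan–Lam-type oxidative copper coupling of alkylboronic esters with amides (C–N bond) together with the copper-catalysed O-methylation of carboxylic acids with methylboronic acid, and to my knowledge neither has been shown for a primary alkyl group bearing β-hydrogens with a carboxylate.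

**Compound list**
1 | methyl eugenol (4-allyl-1,2-dimethoxybenzene) | C=CCc1ccc(OC)c(OC)c1 | starting material
2 | 3-(3,4-dimethoxyphenyl)propanoic acid | COc1ccc(CCC(=O)O)cc1OC | starting material
3 | 2-[3-(3,4-dimethoxyphenyl)propyl]-4,4,5,5-tetramethyl-1,3,2-dioxaborolane | COc1ccc(CCCB2OC(C)(C)C(C)(C)O2)cc1OC | intermediate
4 | sodium 3-(3,4-dimethoxyphenyl)propanoate | COc1ccc(CCC(=O)[O-])cc1OC.[Na+] | intermediate
5 | 3-(3,4-dimethoxyphenyl)propyl 3-(3,4-dimethoxyphenyl)propanoate | COc1ccc(CCCOC(=O)CCc2ccc(OC)c(OC)c2)cc1OC | target

**Totals**
Total step count: 2. Longest linear sequence: 2 (1 → 3 → 5).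

**Steps most likely to fail** (the route has only two steps, so both are given, the riskier first)

Step 2, the proposed new C–O coupling. Possible failures:
- β-hydride or oxidative elimination at copper, which returns alkene 1.
- Transfer of tert-butoxide or silanolate instead of carboxylate, giving the tert-butyl ether or the alcohol.
- Slow boron-to-copper transfer of the alkyl group.
- Cleavage of product 5 by free silanolate.

Fallback with known chemistry, setting out from 3 and coming back at 5: boronate 3 is oxidised with H2O2 and NaOH in THF/H2O at 0 °C to 3-(3,4-dimethoxyphenyl)propan-1-ol F1. F1 is then esterified with acid 2 using DCC and catalytic DMAP in CH2Cl2 at rt (Steglich esterification) to give 5. The C–O bond is then made by acyl substitution rather than at copper.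

Step 1, the iridium-catalysed hydroboration. Possible failures: iridium hydride may isomerise the allyl group of 1 to the conjugated propenyl arene, or give some branched boronate.

Fallback with known chemistry, setting out from 1 and coming back at 3: radical-chain anti-Markovnikov addition of HBr (HBr gas, catalytic dibenzoyl peroxide, hexane, 0 °C) gives 4-(3-bromopropyl)-1,2-dimethoxybenzene F2. F2 is then borylated with B2pin2, CuI (10 mol %), PPh3 and LiOMe in DMF at rt to give 3. The C–B bond is then made by substitution of a primary bromide, not by hydroboration.

**Further compounds**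
F1 | step 2 | 3-(3,4-dimethoxyphenyl)propan-1-ol | COc1ccc(CCCO)cc1OC
F2 | step 1 | 4-(3-bromopropyl)-1,2-dimethoxybenzene | COc1ccc(CCCBr)cc1OC
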